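**Retrosynthetic overview**

1. The C7 hydroperoxide is installed last, by α-oxygenation of the extended dienolate of the 7(11)-en-8-one 23; the two esters come from diol 21, and the diol from α-face dihydroxylation of the C3=C4 alkene of dienone 20.
2. Dienone 20 derives from bicyclic ketone 11: C15 through a C3=C4 enol triflate and methyl coupling, C11–C13 through an acetone aldol and dehydration at C7.
3. Key disconnection: the C5–C10 and C6–C7 bonds are cut together, which unravels both rings to the acyclic, achiral ynone–silyloxydiene 9; rings A and B are formed in the same step by an enantioselective intramolecular Diels–Alder reaction.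
4. Enabling feature: ring B (C5–C6–C7–C8–C9–C10) is a cyclohexanone with its carbonyl at C8, 1,3 to the quaternary ring-fusion carbon C10, and C5 bears the oxygenated C4 of ring A. Ring B is therefore the retron of a 2-silyloxydiene (C7=C8–C9=C10) adding to a C5≡C6 dienophile activated by a C4 ketone, with C1–C4 as the tether that closes ring A.
5. Precursor 9 comes from 5-hexyn-1-ol by carboalumination (fixes the (E)-C9=C10 geometry), oxidation, Weinreb amide formation, silylation and ethynylation.

Key step: step 6

**Remarks before the steps**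

- Locants C1–C15 in the Why lines are the eudesmane locants of the target: ring A = C1–C5 and C10; ring B = C5–C10; C14 = methyl on C10; C15 = methyl on C4; C11–C13 = the three-carbon group on C7. The α-face is the face opposite to the C10 methyl group. In these locants the target is (3R,4S,5R,7S,10R) with a (Z)-configured ester (angelate).
- The enantiomer of the oxazaborolidinium catalyst is chosen to deliver the (R)-configured quaternary carbon in step 6.
- The carbinol carbon of 4 is racemic and C3 of 18 is an epimer mixture; both centres become sp2 in the following step.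

**Route**

Step 1
Reactants: 1 5-hexyn-1-ol
Product: 4 (E)-5-methyloct-5-ene-1,7-diol, via alkenyldimethylalane 2 (not isolated), via lithium alkenylalanate 3 (not isolated)
Conditions: AlMe3 (3 equiv), Cp2ZrCl2 (0.25 equiv), CH2Cl2, 0 °C to rt; n-BuLi, THF, −78 °C; CH3CHO, −78 to 0 °C; aq. Rochelle salt
Reagents that add atoms: trimethylaluminium C[Al](C)C; acetaldehyde CC=O
Why: Negishi zirconium-catalysed carboalumination adds methyl and aluminium syn across the terminal alkyne with methyl on the internal carbon, which fixes the (E)-trisubstituted alkene, and the derived alanate should transfer its alkenyl group to acetaldehyde with retention; the new carbinol centre is racemic and is oxidised away in step 2.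

Step 2
Reactants: 4 (E)-5-methyloct-5-ene-1,7-diol
Product: 5 (E)-5-methyl-7-oxooct-5-enoic acid
Conditions: PhI(OAc)2 (3.3 equiv), TEMPO (0.2 equiv), MeCN/H2O 1:1, rt
Reagents that add atoms: water O
Why: the oxoammonium (TEMPO/PhI(OAc)2) oxidation should take the primary alcohol through the aldehyde hydrate to the acid and the allylic secondary alcohol to the enone in one operation, without touching the trisubstituted alkene or its geometry.

Step 3
Reactants: 5 (E)-5-methyl-7-oxooct-5-enoic acid
Product: 6 (E)-N-methoxy-N,5-dimethyl-7-oxooct-5-enamide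
Conditions: MeNH(OMe)·HCl, EDC·HCl, i-Pr2NEt, DMAP (cat.), CH2Cl2, 0 °C to rt
Reagents that add atoms: N,O-dimethylhydroxylamine hydrochloride CNOC.Cl
Why: carbodiimide amide coupling gives the Weinreb amide, a carbonyl group that is inert to the enolisation of step 4 and is converted into the ynone only in step 5; the β,β-disubstituted enone does not compete as an electrophile.

Step 4
Reactants: 6 (E)-N-methoxy-N,5-dimethyl-7-oxooct-5-enamide
Product: 8 (E)-N-methoxy-N,5-dimethyl-7-[(triisopropylsilyl)oxy]octa-5,7-dienamide, via lithium dienolate 7 (not isolated)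
Conditions: LDA (1.05 equiv), THF, −78 °C; TIPSOTf, −78 to −40 °C; cold aq. NaHCO3
Reagents that add atoms: triisopropylsilyl triflate CC(C)[Si](OS(=O)(=O)C(F)(F)F)(C(C)C)C(C)C
Why: kinetic deprotonation of the methyl ketone at its α'-methyl group (faster than γ-deprotonation and than enolisation of the much less acidic amide) followed by O-silylation should give the cross-conjugated 2-silyloxy-1,3-diene with the (E)-alkene untouched.

Step 5
Reactants: 8 (E)-N-methoxy-N,5-dimethyl-7-[(triisopropylsilyl)oxy]octa-5,7-dienamide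
Product: 9 (E)-7-methyl-9-[(triisopropylsilyl)oxy]deca-7,9-dien-1-yn-3-one
Conditions: HC≡CMgBr (2.5 equiv), THF, 0 °C; inverse quench into cold 0.5 M aq. HCl/Et2O; used at once, kept cold
Reagents that add atoms: ethynylmagnesium bromide C#C[Mg]Br
Why: Weinreb ketone synthesis: the magnesium chelate of the tetrahedral adduct prevents over-addition and releases the terminal ynone only on the acidic quench, which also keeps the liberated N,O-dimethylhydroxylamine from adding to the ynone; the silyl dienol ether tolerates the Grignard reagent.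

Step 6
Reactants: 9 (E)-7-methyl-9-[(triisopropylsilyl)oxy]deca-7,9-dien-1-yn-3-one
Product: 10 (R)-4a-methyl-6-[(triisopropylsilyl)oxy]-3,4,4a,7-tetrahydronaphthalen-1(2H)-one
Conditions: o-tolyl-CBS-oxazaborolidine activated with Tf2NH (20 mol% each, catalyst enantiomer selected for (R)-10), CH2Cl2 (0.02 M), −78 to −40 °C
Reagents that add atoms: none
Why: Proposed new method: coordination of the C4 carbonyl to the cationic boron of the oxazaborolidinium lowers the alkyne LUMO, and the 2-silyloxydiene C7=C8(OSi)–C9=C10 adds across C5≡C6 in a concerted, asynchronous [4+2] (C6–C7 leading, C5–C10 following), so that both bonds form in one event; the closest known reactions are the cationic-oxazaborolidine-catalysed enantioselective Diels–Alder reactions of acetylenic ketones and of 2-(triisopropylsilyloxy)butadiene and the thermal intramolecular Diels–Alder reaction of alkynones, which have not been combined in an enantioselective intramolecular case that creates a quaternary carbon. Ring B (a cyclohexa-1,4-diene) is closed by the cycloaddition itself and ring A (a cyclohexanone) by the four-atom C1–C4 tether in the fused type 1 mode, the tether sitting on the diene terminus. The only new stereocentre, quaternary C10, is set by the catalyst, which binds the carbonyl and shields one face of the conjugated alkyne π system so that the diene terminus is engaged through one of its enantiotopic faces. Regioselectivity is doubly secured: the tether allows only the fused mode, and this coincides with the electronic preference (nucleophilic C7 to the β-carbon C6, acyl carbon para to the silyloxy group). An alkyne dienophile leaves no endo/exo question, so the ring-fusion hydrogen at C5 is deferred to step 7; the (E)-geometry of C9=C10 from step 1 puts the tether on the outside of the diene so that the reacting conformation is reachable, and the low temperature suppresses the uncatalysed racemic background.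

Step 7
Reactants: 10 (R)-4a-methyl-6-[(triisopropylsilyl)oxy]-3,4,4a,7-tetrahydronaphthalen-1(2H)-one
Product: 11 (4aR,8aR)-4a-methyl-6-[(triisopropylsilyl)oxy]-3,4,4a,7,8,8a-hexahydronaphthalen-1(2H)-one
Conditions: H2 (1 atm), 5% Pd/C, EtOAc, 0 °C, stopped after 1 equiv H2
Reagents that add atoms: none
Why: heterogeneous catalytic hydrogenation should add H2 syn to the conjugated C5=C6 bond (much faster than to the hindered trisubstituted silyl enol ether) from the α-face, opposite to the pseudoaxial C10 methyl group, which sets the C5 hydrogen trans to that methyl group (trans ring fusion).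

Step 8
Reactants: 11 (4aR,8aR)-4a-methyl-6-[(triisopropylsilyl)oxy]-3,4,4a,7,8,8a-hexahydronaphthalen-1(2H)-one
Product: 13 (4aR,8aR)-4a-methyl-6-[(triisopropylsilyl)oxy]-3,4,4a,7,8,8a-hexahydronaphthalen-1-yl trifluoromethanesulfonate, via lithium enolate 12 (not isolated)
Conditions: LDA, THF, −78 °C; PhNTf2, −78 to 0 °C; aq. NH4Cl
Reagents that add atoms: N-phenylbis(trifluoromethanesulfonimide) O=S(=O)(N(c1ccccc1)S(=O)(=O)C(F)(F)F)C(F)(F)F
Why: kinetic deprotonation removes a proton from the C3 methylene and not from the hindered ring-fusion methine C5 (so C5 is not epimerised), and the enolate is trapped on oxygen as the C3=C4 enol triflate.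

Step 9
Reactants: 13 (4aR,8aR)-4a-methyl-6-[(triisopropylsilyl)oxy]-3,4,4a,7,8,8a-hexahydronaphthalen-1-yl trifluoromethanesulfonate
Product: 14 triisopropyl{[(4aS,8aS)-5,8a-dimethyl-3,4,4a,7,8,8a-hexahydronaphthalen-2-yl]oxy}silane
Conditions: MeMgBr, Fe(acac)3 (5 mol%), THF/NMP, −30 to 0 °C
Reagents that add atoms: methylmagnesium bromide C[Mg]Br
Why: iron-catalysed Kumada-type cross-coupling of an alkenyl triflate with a methyl Grignard reagent replaces the triflate by the C15 methyl group without moving the double bond; the silyl enol ether is inert.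

Step 10
Reactants: 14 triisopropyl{[(4aS,8aS)-5,8a-dimethyl-3,4,4a,7,8,8a-hexahydronaphthalen-2-yl]oxy}silane
Product: 15 (4aR,8aR)-5,8a-dimethyl-3,4,4a,7,8,8a-hexahydronaphthalen-2(1H)-one
Conditions: TBAF (1.1 equiv), AcOH (1.5 equiv), THF, 0 °C
Reagents that add atoms: none
Why: fluoride cleaves the Si–O bond of the silyl enol ether and the enolate is protonated by acetic acid to the C8 ketone; the buffered medium should avoid migration of the C3=C4 alkene, and no stereocentre is affected.

Step 11
Reactants: 15 (4aR,8aR)-5,8a-dimethyl-3,4,4a,7,8,8a-hexahydronaphthalen-2(1H)-one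
Product: 18 (4aR,8aR)-3-(2-hydroxypropan-2-yl)-5,8a-dimethyl-3,4,4a,7,8,8a-hexahydronaphthalen-2(1H)-one (C3 epimers), via lithium enolate 16 (not isolated), via chlorozinc enolate 17 (not isolated)
Conditions: LDA, THF, −78 °C; ZnCl2, −78 °C; acetone, −78 to −40 °C; aq. NH4Cl
Reagents that add atoms: acetone CC(C)=O
Why: kinetic deprotonation of the C8 ketone occurs at the unhindered C7 methylene and not at C9, which is flanked by the quaternary C10, and the zinc enolate adds to acetone (directed aldol reaction) with little retro-aldol or proton transfer; the configuration at C7 is irrelevant because C7 becomes sp2 in step 12.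

Step 12
Reactants: 18 (4aR,8aR)-3-(2-hydroxypropan-2-yl)-5,8a-dimethyl-3,4,4a,7,8,8a-hexahydronaphthalen-2(1H)-one
Product: 20 (4aR,8aR)-5,8a-dimethyl-3-(propan-2-ylidene)-3,4,4a,7,8,8a-hexahydronaphthalen-2(1H)-one, via tertiary mesylate 19 (not isolated)
Conditions: MsCl, Et3N (excess), DMAP (cat.), CH2Cl2, 0 °C to rt; then DBU (0.3 equiv), rt
Reagents that add atoms: none
Why: the tertiary β-hydroxy ketone is mesylated through sulfene and eliminates (E1cB) to the enone, and DBU equilibrates any β,γ-unsaturated isomer into the conjugated isopropylidene ketone.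

Step 13
Reactants: 20 (4aR,8aR)-5,8a-dimethyl-3-(propan-2-ylidene)-3,4,4a,7,8,8a-hexahydronaphthalen-2(1H)-one
Product: 21 (4aR,5S,6R,8aR)-5,6-dihydroxy-5,8a-dimethyl-3-(propan-2-ylidene)octahydronaphthalen-2(1H)-one
Conditions: OsO4 (2 mol%), NMO (1.3 equiv), acetone/H2O 8:1, 0 °C to rt
Reagents that add atoms: N-methylmorpholine N-oxide C[N+]1([O-])CCOCC1; water O
Why: Upjohn dihydroxylation: OsO4 should add to the electron-richer trisubstituted C3=C4 alkene (the tetrasubstituted, electron-poor enone alkene reacts much more slowly) from the α-face, opposite to the C10 methyl group that is 1,3-diaxial to the β-face of C4, which sets C3 and C4 together as the 3α,4α-cis-diol with the C15 methyl group β.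

Step 14
Reactants: 21 (4aR,5S,6R,8aR)-5,6-dihydroxy-5,8a-dimethyl-3-(propan-2-ylidene)octahydronaphthalen-2(1H)-one
Product: 22 (1S,2R,4aR,8aR)-1-hydroxy-1,4a-dimethyl-6-oxo-7-(propan-2-ylidene)decahydronaphthalen-2-yl (Z)-2-methylbut-2-enoate
Conditions: angelic acid (3 equiv), 2,4,6-trichlorobenzoyl chloride (3 equiv), Et3N, toluene, rt; then 21, 75 °C (no DMAP)
Reagents that add atoms: angelic acid C/C=C(/C)C(=O)O
Why: Yamaguchi-type esterification through the mixed anhydride acylates only the secondary C3 hydroxyl (the tertiary C4 hydroxyl does not react under these conditions), and leaving out DMAP should suppress isomerisation of the (Z)-angelate to the (E)-tiglate.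

Step 15
Reactants: 22 (1S,2R,4aR,8aR)-1-hydroxy-1,4a-dimethyl-6-oxo-7-(propan-2-ylidene)decahydronaphthalen-2-yl (Z)-2-methylbut-2-enoate
Product: 23 (1S,2R,4aR,8aR)-1-acetoxy-1,4a-dimethyl-6-oxo-7-(propan-2-ylidene)decahydronaphthalen-2-yl (Z)-2-methylbut-2-enoate
Conditions: Ac2O (10 equiv), DMAP (2 equiv), Et3N, CH2Cl2, 40 °C
Reagents that add atoms: acetic anhydride CC(=O)OC(C)=O
Why: DMAP-catalysed acetylation with a large excess of anhydride esterifies the remaining tertiary, equatorial C4 hydroxyl; no stereocentre is touched.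

Step 16
Reactants: 23 (1S,2R,4aR,8aR)-1-acetoxy-1,4a-dimethyl-6-oxo-7-(propan-2-ylidene)decahydronaphthalen-2-yl (Z)-2-methylbut-2-enoate
Product: 25 (1S,2R,4aR,7S,8aR)-1-acetoxy-7-hydroperoxy-1,4a-dimethyl-6-oxo-7-(prop-1-en-2-yl)decahydronaphthalen-2-yl (Z)-2-methylbut-2-enoate, via potassium dienolate 24 (not isolated)
Conditions: KOt-Bu (1.5 equiv), THF/t-BuOH 5:1, O2 (1 atm), −25 °C, short reaction time; AcOH quench at −25 °C
Reagents that add atoms: dioxygen O=O
Why: under equilibrating conditions tert-butoxide should remove a γ-proton of the isopropylidene ketone to give the extended dienolate, which is oxygenated by O2 at its α-carbon C7 (base-mediated enolate autoxidation to a tertiary α-hydroperoxy ketone, which has no hydrogen for Kornblum–DeLaMare decomposition); O2 should enter axially from the α-face, anti to the C10 methyl group, leaving the isopropenyl group equatorial.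

**Compound list**

1 | 5-hexyn-1-ol | C#CCCCCO | starting material
2 | (E)-alkenyldimethylalane from carboalumination of 1 (O-aluminated) | C[Al](C)/C=C(\C)CCCCO[Al](C)C | intermediate (not isolated)
3 | lithium butyl(dimethyl)alkenylalanate derived from 2 | [Li+].CCCC[Al-](C)(C)/C=C(\C)CCCCO[Al](C)C | intermediate (not isolated)
4 | (E)-5-methyloct-5-ene-1,7-diol (racemic at C7) | CC(O)/C=C(\C)CCCCO | intermediate
5 | (E)-5-methyl-7-oxooct-5-enoic acid | CC(=O)/C=C(\C)CCCC(=O)O | intermediate
6 | (E)-N-methoxy-N,5-dimethyl-7-oxooct-5-enamide | CC(=O)/C=C(\C)CCCC(=O)N(C)OC | intermediate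
7 | lithium dienolate of 6 (enolised at the methyl group) | [Li]OC(=C)/C=C(\C)CCCC(=O)N(C)OC | intermediate (not isolated)
8 | (E)-N-methoxy-N,5-dimethyl-7-[(triisopropylsilyl)oxy]octa-5,7-dienamide | C=C(O[Si](C(C)C)(C(C)C)C(C)C)/C=C(\C)CCCC(=O)N(C)OC | intermediate
9 | (E)-7-methyl-9-[(triisopropylsilyl)oxy]deca-7,9-dien-1-yn-3-one | C#CC(=O)CCC/C(C)=C/C(=C)O[Si](C(C)C)(C(C)C)C(C)C | intermediate
10 | (R)-4a-methyl-6-[(triisopropylsilyl)oxy]-3,4,4a,7-tetrahydronaphthalen-1(2H)-one | C1C=C2[C@](C)(CCCC2=O)C=C1O[Si](C(C)C)(C(C)C)C(C)C | intermediate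
11 | (4aR,8aR)-4a-methyl-6-[(triisopropylsilyl)oxy]-3,4,4a,7,8,8a-hexahydronaphthalen-1(2H)-one (trans-fused) | C1C[C@@H]2[C@](C)(CCCC2=O)C=C1O[Si](C(C)C)(C(C)C)C(C)C | intermediate
12 | lithium (4aR,8aR)-4a-methyl-6-[(triisopropylsilyl)oxy]-3,4,4a,7,8,8a-hexahydronaphthalen-1-olate | C1C[C@@H]2[C@](C)(CCC=C2O[Li])C=C1O[Si](C(C)C)(C(C)C)C(C)C | intermediate (not isolated)
13 | (4aR,8aR)-4a-methyl-6-[(triisopropylsilyl)oxy]-3,4,4a,7,8,8a-hexahydronaphthalen-1-yl trifluoromethanesulfonate | C1C[C@@H]2[C@](C)(CCC=C2OS(=O)(=O)C(F)(F)F)C=C1O[Si](C(C)C)(C(C)C)C(C)C | intermediate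
14 | triisopropyl{[(4aS,8aS)-5,8a-dimethyl-3,4,4a,7,8,8a-hexahydronaphthalen-2-yl]oxy}silane | C1C[C@@H]2[C@](C)(CCC=C2C)C=C1O[Si](C(C)C)(C(C)C)C(C)C | intermediate
15 | (4aR,8aR)-5,8a-dimethyl-3,4,4a,7,8,8a-hexahydronaphthalen-2(1H)-one | C1C[C@@H]2[C@](C)(CCC=C2C)CC1=O | intermediate
16 | lithium (4aR,8aR)-5,8a-dimethyl-1,4,4a,7,8,8a-hexahydronaphthalen-2-olate | C=1C[C@@H]2[C@](C)(CCC=C2C)CC=1O[Li] | intermediate (not isolated)
17 | chlorozinc enolate corresponding to 16 | C=1C[C@@H]2[C@](C)(CCC=C2C)CC=1O[Zn]Cl | intermediate (not isolated)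
18 | (4aR,8aR)-3-(2-hydroxypropan-2-yl)-5,8a-dimethyl-3,4,4a,7,8,8a-hexahydronaphthalen-2(1H)-one (C3 epimers) | CC(C)(O)C1C[C@@H]2[C@](C)(CCC=C2C)CC1=O | intermediate
19 | tertiary methanesulfonate of 18 | CC(C)(OS(C)(=O)=O)C1C[C@@H]2[C@](C)(CCC=C2C)CC1=O | intermediate (not isolated)
20 | (4aR,8aR)-5,8a-dimethyl-3-(propan-2-ylidene)-3,4,4a,7,8,8a-hexahydronaphthalen-2(1H)-one (eudesma-3,7(11)-dien-8-one) | CC(C)=C1C[C@@H]2[C@](C)(CCC=C2C)CC1=O | intermediate
21 | (4aR,5S,6R,8aR)-5,6-dihydroxy-5,8a-dimethyl-3-(propan-2-ylidene)octahydronaphthalen-2(1H)-one (3α,4α-diol) | CC(C)=C1C[C@@H]2[C@](C)(CC[C@@H](O)[C@@]2(C)O)CC1=O | intermediate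
22 | (1S,2R,4aR,8aR)-1-hydroxy-1,4a-dimethyl-6-oxo-7-(propan-2-ylidene)decahydronaphthalen-2-yl (Z)-2-methylbut-2-enoate | CC(C)=C1C[C@@H]2[C@](C)(CC[C@@H](OC(=O)/C(C)=C\C)[C@@]2(C)O)CC1=O | intermediate
23 | (1S,2R,4aR,8aR)-1-acetoxy-1,4a-dimethyl-6-oxo-7-(propan-2-ylidene)decahydronaphthalen-2-yl (Z)-2-methylbut-2-enoate | CC(C)=C1C[C@@H]2[C@](C)(CC[C@@H](OC(=O)/C(C)=C\C)[C@@]2(C)OC(C)=O)CC1=O | intermediate
24 | potassium dienolate of 23 (C7=C8 enolate, C11=C12 alkene) | C=C(C)C=1C[C@@H]2[C@](C)(CC[C@@H](OC(=O)/C(C)=C\C)[C@@]2(C)OC(C)=O)CC=1O[K] | intermediate (not isolated)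
25 | (1S,2R,4aR,7S,8aR)-1-acetoxy-7-hydroperoxy-1,4a-dimethyl-6-oxo-7-(prop-1-en-2-yl)decahydronaphthalen-2-yl (Z)-2-methylbut-2-enoate (CNP0360871.1) | C=C(C)[C@@]1(OO)C[C@@H]2[C@](C)(CC[C@@H](OC(=O)/C(C)=C\C)[C@@]2(C)OC(C)=O)CC1=O | target

**Step count and risks**

Total step count: 16. Longest linear sequence: 16 (the route is fully linear).

Steps most likely to fail:

1. Step 6 (bears the label "Proposed new method:"). The catalyst may discriminate poorly between the two faces at the hindered, methyl-bearing diene terminus, or the acidic catalyst may cleave the silyl dienol ether faster than the cycloaddition proceeds. The fallback uses known chemistry, sets out from 9 and returns at 11. Thermal intramolecular Diels–Alder reaction of 9 (toluene, 110 °C, BHT) should give 10 together with its mirror image, (S)-4a-methyl-6-[(triisopropylsilyl)oxy]-3,4,4a,7-tetrahydronaphthalen-1(2H)-one F1. Hydrogenation as in step 7 then gives 11 and its enantiomer, (4aS,8aS)-4a-methyl-6-[(triisopropylsilyl)oxy]-3,4,4a,7,8,8a-hexahydronaphthalen-1(2H)-one F2. The pair is resolved by sulfoximine resolution: addition of lithiated (S)-N,S-dimethyl-S-phenylsulfoximine (THF, −78 °C) gives two diastereomers, the β-hydroxysulfoximine adduct of 11 F3 and the β-hydroxysulfoximine adduct of the enantiomer F4, to be separated by chromatography. Thermolysis of F3 (toluene, 120 °C) releases the sulfoximine and returns enantiopure 11.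

2. Step 16. Oxygenation may take place at the wrong carbon of the enolate manifold (the γ-carbon C12 or the α'-carbon C9), the alkoxide or the peroxide anion may remove or shift the ester groups, or the α-hydroperoxy ketone may be cleaved between C7 and C8 by base. The fallback avoids strong base, sets out from 23 and returns at 25. Soft enolisation (Et3SiOTf, Et3N, CH2Cl2, −20 °C) should give the extended silyl dienol ether, (1S,2R,4aR,8aR)-1-acetoxy-1,4a-dimethyl-7-(prop-1-en-2-yl)-6-[(triethylsilyl)oxy]-1,2,3,4,4a,5,8,8a-octahydronaphthalen-2-yl (Z)-2-methylbut-2-enoate F5. Sensitised photooxygenation (O2, tetraphenylporphyrin, visible light, CH2Cl2, −78 °C) then gives, by the silatropic ene reaction of singlet oxygen with the silyl enol ether, the α-silylperoxy ketone, (1S,2R,4aR,7S,8aR)-1-acetoxy-1,4a-dimethyl-6-oxo-7-(prop-1-en-2-yl)-7-[(triethylsilyl)peroxy]decahydronaphthalen-2-yl (Z)-2-methylbut-2-enoate F6. Methanolysis (PPTS, MeOH, 0 °C) frees the hydroperoxide 25.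

3. Step 7. Hydrogen may be delivered to both faces of the C5=C6 bond (giving some cis-fused ketone), or the silyl enol ether double bond may be reduced as well. The fallback sets the ring fusion by protonation instead of by delivery from a catalyst surface; it sets out from 10 and returns at 11. Dissolving-metal reduction of the enone (Li, liquid NH3/THF, t-BuOH 1 equiv, −78 °C) should give lithium (R)-4a-methyl-6-[(triisopropylsilyl)oxy]-2,3,4,4a,7,8-hexahydronaphthalen-1-olate F7. Kinetic protonation with solid NH4Cl at −78 °C, axial and opposite to the angular methyl group, should then give 11.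

Further compounds
F1 | step 6 | (S)-4a-methyl-6-[(triisopropylsilyl)oxy]-3,4,4a,7-tetrahydronaphthalen-1(2H)-one (enantiomer of 10) | C1C=C2[C@@](C)(CCCC2=O)C=C1O[Si](C(C)C)(C(C)C)C(C)C
F2 | step 6 | (4aS,8aS)-4a-methyl-6-[(triisopropylsilyl)oxy]-3,4,4a,7,8,8a-hexahydronaphthalen-1(2H)-one (enantiomer of 11) | C1C[C@H]2[C@@](C)(CCCC2=O)C=C1O[Si](C(C)C)(C(C)C)C(C)C
F3 | step 6 | β-hydroxysulfoximine adduct of 11: (S)-N-methyl-S-phenyl-S-{[(1S,4aR,8aR)-1-hydroxy-4a-methyl-6-[(triisopropylsilyl)oxy]-1,2,3,4,4a,7,8,8a-octahydronaphthalen-1-yl]methyl}sulfoximine | C1C[C@@H]2[C@](C)(CCC[C@@]2(O)C[S@@](=O)(=NC)c3ccccc3)C=C1O[Si](C(C)C)(C(C)C)C(C)C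
F4 | step 6 | β-hydroxysulfoximine adduct of the enantiomer F2: (S)-N-methyl-S-phenyl-S-{[(1R,4aS,8aS)-1-hydroxy-4a-methyl-6-[(triisopropylsilyl)oxy]-1,2,3,4,4a,7,8,8a-octahydronaphthalen-1-yl]methyl}sulfoximine | C1C[C@H]2[C@@](C)(CCC[C@]2(O)C[S@@](=O)(=NC)c3ccccc3)C=C1O[Si](C(C)C)(C(C)C)C(C)C
F5 | step 16 | (1S,2R,4aR,8aR)-1-acetoxy-1,4a-dimethyl-7-(prop-1-en-2-yl)-6-[(triethylsilyl)oxy]-1,2,3,4,4a,5,8,8a-octahydronaphthalen-2-yl (Z)-2-methylbut-2-enoate | C=C(C)C=1C[C@@H]2[C@](C)(CC[C@@H](OC(=O)/C(C)=C\C)[C@@]2(C)OC(C)=O)CC=1O[Si](CC)(CC)CC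
F6 | step 16 | (1S,2R,4aR,7S,8aR)-1-acetoxy-1,4a-dimethyl-6-oxo-7-(prop-1-en-2-yl)-7-[(triethylsilyl)peroxy]decahydronaphthalen-2-yl (Z)-2-methylbut-2-enoate | C=C(C)[C@@]1(OO[Si](CC)(CC)CC)C[C@@H]2[C@](C)(CC[C@@H](OC(=O)/C(C)=C\C)[C@@]2(C)OC(C)=O)CC1=O
F7 | step 7 | lithium (R)-4a-methyl-6-[(triisopropylsilyl)oxy]-2,3,4,4a,7,8-hexahydronaphthalen-1-olate | C1CC2=C(O[Li])CCC[C@]2(C)C=C1O[Si](C(C)C)(C(C)C)C(C)C
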